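Target is the product you want, and in both earlier runs it leaks into isomer of the product B at a rate you can read by hand. Count that leak's turnovers before you trust any fit.

| flask | substrate | reagent | catalyst | remark | time |
|---|---|---|---|---|---|
| Tuesday's | 0.020 M | 2.5 equiv | 1.5 mol% | run made earlier |  |
| Friday's | 0.040 M | 2.5 equiv | 1 mol% | run made earlier |  |
| north-east | 0.020 M | 2.50 equiv | 1 mol% |  | 2.0 h |
| south-east | 0.020 M | 3.80 equiv | 1 mol% |  | 2.0 h |

| run | time / min | substrate / % | isomer of the product B / % | target / % | isomer of the product A / % |
|---|---|---|---|---|---|
| Tuesday's | 3.00 | 66.7 | 0.3 | 30.9 | 1.1 |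
| Tuesday's | 6.00 | 49.1 | 1.6 | 46.6 | 1.3 |
| Tuesday's | 12.0 | 31.5 | 3.5 | 61.6 | 3.9 |
| Tuesday's | 20.0 | 22.6 | 7.2 | 65.6 | 4.4 |
| Tuesday's | 40.0 | 15.3 | 18.1 | 59.2 | 8.9 |
| Friday's | 3.00 | 48.7 | 0.7 | 48.7 | 1.6 |
| Friday's | 6.00 | 30.2 | 0.2 | 65.7 | 1.3 |
| Friday's | 12.0 | 16.0 | 3.5 | 76.6 | 4.0 |
| Friday's | 20.0 | 9.8 | 8.1 | 77.0 | 6.5 |
| Friday's | 40.0 | 7.2 | 14.5 | 68.4 | 10.3 |

(readings scatter by 0.5 percentage points)

- a reading or a percentage of target counts all its forms, free or not

1. which of these there is most of at the end, counted by the substrate in it, north-east (isomer of the product B / isomer of the product A / substrate / target)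
2. which of these there is most of at the end, counted by the substrate in it, south-east (isomer of the product B / isomer of the product A / substrate / target)
3. final amount of the leader among these, as a percentage of the substrate charged, in north-east
4. final amount of the leader among these, as a percentage of the substrate charged, in south-east

North-east looks nearly the same as Tuesday's run: same c(substrate), same equivalents of reagent, less catalyst. Take the stretch from 20.0 min to 40.0 min. Treated as pseudo-first-order, isomer of the product B gains 0.00873 /min of the standing target in Tuesday's run and 0.00440 /min in Friday's.

Friday's c(catalyst) is higher, 4.00 × 10⁻⁴ M against 3.00 × 10⁻⁴ M, yet its leak is slower. So I don't tie this leak to catalyst. Look instead at spare reagent, what remains once each substrate has taken one reagent: Tuesday's 0.0300 M against Friday's 0.0600 M. Both leaks are readings with their scatter, and two of them give no law, so I only borrow. North-east has Tuesday's spare reagent, 0.0300 M, so I lend it Tuesday's leak. South-east's 0.0560 M stands close to Friday's, so I lend it Friday's leak.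

My drain count is the lent leak times the run time. It comes to 1.05 in north-east and 0.528 in south-east. Above 0.693, more than half of what passed through target has left it. North-east lies above, so I call isomer of the product B there. South-east lies below, so I call target.

Tuesday's last reading leaves 75.8 % outside substrate and isomer of the product A. Split by the count, that pool gives me 49.3 % in north-east and 44.7 % in south-east.

The forecast names isomer of the product B at 35 % and target at 32 %, saying “reagent seems to protect target, probably by binding it”. Its leaders match mine, and its amounts are lower than mine.

The flask gives isomer of the product B at 41.8 % in north-east and target at 46.9 % in south-east.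

    substrate + reagent ⇌ target (K = 75.0 /M, k = 3.00 /M/min)
    substrate + reagent ⇌ isomer of the product A (K = 1200 /M, k = 0.0900 /M/min)
    target + catalyst ⇌ isomer of the product A + catalyst, rate k3*[catalyst]*[target] forward; the back reaction follows from the equilibrium constant (k = 19.0 /M/min)
    reagent + target ⇌ idle adduct, settled at all times (K = 49.0 /M)
    target ⇌ isomer of the product B (K = 11.0, k = 0.0180 /min)

The forecast parts from the flask on substrate: it expected about 26 % in north-east, and 7.75 % stands there. Target here includes idle adduct. Read back from the end amounts, the north-east count is 0.782 against my 1.05, and the south-east count is 0.569 against my 0.528. Now take a neighbour, south-east itself read at 8.0 h. The same lent leak gives a count of 2.11, above 0.693. That neighbour ends with target at 18.4 % and isomer of the product B at 55.4 %.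

(The data stem from a simulated flask with constants of no real substance; the scatter is artificial.)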